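**Plan**

- Retrosynthesis: the C19 acetate, the 2α‑OH and the 15‑OH go back to a C19 ester, a C2 silyl enol ether and a silyl ether. Bonds C5–C10 and C3–C4 are then cut together (retro‑[4+2]), which opens ring A and ring B at once to an acyclic tetraene. The tetraene is cut at C4=C5 (olefination), C1=C2 (Wittig) and C8–C9 (epoxide opening) to geraniol (C9–C15, C10, C20, C1) and a C5–C8 alkenyl iodide.
- Forward: geraniol → C1 hydroxylation → asymmetric epoxidation → alkenyl opening at C9 → methyl enone (C10=C1–C2) and Z‑enoate (C4=C5) → 2‑silyloxydiene → one thermal intramolecular Diels–Alder reaction that closes rings A and B together → ester to acetate, enol ether to ketone, ketone to alcohol.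
- Enabling feature: ring A carries oxygen on C2 and an oxidised carbon (C19) on C4. C2–O can therefore be the silyloxy group of a diene C3=C2–C1=C10, and C19 the ester that activates a C4=C5 dienophile. The C7=C8 bond of ring B sits ready‑made in the tether C6–C9, so the ring‑fusion bond C5–C10 is the bond that closes ring B.
- Stereochemistry: C9 from the Sharpless epoxidation (inverted once on opening); C10, C5 and C4 from C9 and the alkene geometries (1(10)E, 4Z, 7Z) in the cycloaddition; C2 from a thermodynamically controlled ketone reduction; 13E from geraniol.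

Key step: step 11

Assumption: labdane numbering (C1–C20) is used for the atoms of every compound, also the acyclic ones; (1‑methoxyethyl)triphenylphosphonium chloride is treated as a stock Wittig salt (otherwise one step from PPh3 and 1‑chloroethyl methyl ether). TBS = tert‑butyldimethylsilyl, TBDPS = tert‑butyldiphenylsilyl.

**Route**

Step 1
Reactants: 1 geraniol
Product: 2 geranyl TBDPS ether
Conditions: TBDPSCl, imidazole, DMF, 25 °C
Reagents that add atoms: tert‑butyl(chloro)diphenylsilane, CC(C)(C)[Si](Cl)(c1ccccc1)c1ccccc1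
Why: Imidazole‑promoted silylation of the primary allylic alcohol masks O15 with a group that should survive every step up to the final fluoride treatment; no stereocentre is formed.

Step 2
Reactants: 2 geranyl TBDPS ether
Product: 3 (2E,6E)-8-(TBDPS‑oxy)-2,6-dimethylocta-2,6-dien-1-ol
Conditions: SeO2 (cat.), t‑BuOOH, salicylic acid (cat.), CH2Cl2, 25 °C
Reagents that add atoms: selenium dioxide, O=[Se]=O (oxygen carrier); tert‑butyl hydroperoxide, CC(C)(C)OO
Why: Riley allylic oxidation (ene reaction then [2,3] shift) attacks the E‑methyl group of the terminal trisubstituted alkene, so C1 is hydroxylated with the 9(10)E geometry kept, while the alkene next to the silyl ether is deactivated.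

Step 3
Reactants: 3 (2E,6E)-8-(TBDPS‑oxy)-2,6-dimethylocta-2,6-dien-1-ol
Product: 4 [(2S,3S)-3-[(3E)-5-(TBDPS‑oxy)-3-methylpent-3-en-1-yl]-2-methyloxiran-2-yl]methanol
Conditions: Ti(OiPr)4, L‑(+)-diethyl tartrate, t‑BuOOH, 4 Å MS, CH2Cl2, −20 °C
Reagents that add atoms: tert‑butyl hydroperoxide, CC(C)(C)OO
Why: Sharpless asymmetric epoxidation: the titanium tartrate complex binds the allylic alcohol and L‑(+)-tartrate should deliver oxygen to the face that gives the (2S,3S)-epoxide, which sets C9 (and, for the time being, C10); the other alkene is not an allylic alcohol and is left alone.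

Step 4
Reactants: 5 3-(TBS‑oxy)propanal
Product: 6 tert‑butyl{[(3Z)-4-iodopent-3-en-1-yl]oxy}dimethylsilane
Conditions: EtPPh3I, n‑BuLi, THF, 25 °C; I2, −78 °C; NaN(SiMe3)2, −20 °C; then 5, −78 → −20 °C
Reagents that add atoms: ethyltriphenylphosphonium iodide, CC[P+](c1ccccc1)(c1ccccc1)c1ccccc1.[I-]; iodine, II
Why: Stork–Zhao‑type Wittig olefination with the α‑iodo ylide Ph3P=C(I)CH3, which should give the (Z)-2-iodoalkene (iodine cis to the chain) and so presets the 7Z geometry.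

Step 5
Reactants: 6 tert‑butyl{[(3Z)-4-iodopent-3-en-1-yl]oxy}dimethylsilane; 4 [(2S,3S)-3-[(3E)-5-(TBDPS‑oxy)-3-methylpent-3-en-1-yl]-2-methyloxiran-2-yl]methanol
Product: 9 (2R,3S,6E)-8-(TBDPS‑oxy)-3-[(2Z)-5-(TBS‑oxy)pent-2-en-2-yl]-2,6-dimethyloct-6-ene-1,2-diol, via alkenyllithium 7 (not isolated), via alkenylmagnesium bromide 8 (not isolated)
Conditions: 6 (3 equiv), t‑BuLi (6 equiv), Et2O, −78 °C; MgBr2·OEt2, −78 → 0 °C; CuI (10 mol%), then 4, THF, −30 → 0 °C
Reagents that add atoms: none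
Why: Iodine–lithium exchange with retention, transmetalation and copper‑catalysed SN2 opening of the trisubstituted epoxide at its less substituted carbon C9 with inversion should form the C8–C9 bond and give C9 its final configuration, one equivalent of 8 being spent on the hydroxyl group.

Step 6
Reactants: 9 (2R,3S,6E)-8-(TBDPS‑oxy)-3-[(2Z)-5-(TBS‑oxy)pent-2-en-2-yl]-2,6-dimethyloct-6-ene-1,2-diol
Product: 10 (2R,3S,6E)-8-(TBDPS‑oxy)-3-[(2Z)-5-(TBS‑oxy)pent-2-en-2-yl]-2-hydroxy-2,6-dimethyloct-6-enal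
Conditions: SO3·pyridine, DMSO, i‑Pr2NEt, CH2Cl2, 0 °C
Reagents that add atoms: none
Why: Parikh–Doering oxidation takes the primary alcohol to the aldehyde and cannot touch the tertiary alcohol, and because the α‑carbon is fully substituted nothing can epimerise.

Step 7
Reactants: 10 (2R,3S,6E)-8-(TBDPS‑oxy)-3-[(2Z)-5-(TBS‑oxy)pent-2-en-2-yl]-2-hydroxy-2,6-dimethyloct-6-enal
Product: 13 (3E,5S,6Z)-5-[(3E)-5-(TBDPS‑oxy)-3-methylpent-3-en-1-yl]-9-hydroxy-4,6-dimethylnona-3,6-dien-2-one, via methoxy enol ether 11 (not isolated), via silylated enone 12 (not isolated)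
Conditions: Ph3P+CH(OMe)CH3 Cl− (3 equiv), KN(SiMe3)2, THF, −78 → 0 °C; then 1 M HCl, THF, 25 °C
Reagents that add atoms: (1‑methoxyethyl)triphenylphosphonium chloride, COC(C)[P+](c1ccccc1)(c1ccccc1)c1ccccc1.[Cl-]; water, O
Why: The Wittig reaction gives the 2‑methoxy enol ether, and aqueous acid should then ionise the tertiary allylic alcohol to the oxocarbenium‑stabilised allyl cation and hydrolyse it to the transposed enone (Stork–Danheiser‑type transposition), the E isomer being favoured under these equilibrating conditions and separated from any Z isomer, while the same acid removes the primary TBS ether.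

Step 8
Reactants: 13 (3E,5S,6Z)-5-[(3E)-5-(TBDPS‑oxy)-3-methylpent-3-en-1-yl]-9-hydroxy-4,6-dimethylnona-3,6-dien-2-one
Product: 14 (3Z,5S,6E)-5-[(3E)-5-(TBDPS‑oxy)-3-methylpent-3-en-1-yl]-4,6-dimethyl-8-oxonona-3,6-dienal
Conditions: Dess–Martin periodinane, NaHCO3, CH2Cl2, 0 °C
Reagents that add atoms: none
Why: Buffered Dess–Martin oxidation should give the β,γ‑unsaturated aldehyde without acid or base strong enough to move the 7Z alkene into conjugation.

Step 9
Reactants: 14 (3Z,5S,6E)-5-[(3E)-5-(TBDPS‑oxy)-3-methylpent-3-en-1-yl]-4,6-dimethyl-8-oxonona-3,6-dienal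
Product: 15 methyl (2Z,5Z,7S,8E)-7-[(3E)-5-(TBDPS‑oxy)-3-methylpent-3-en-1-yl]-2,6,8-trimethyl-10-oxoundeca-2,5,8-trienoate
Conditions: methyl 2-[bis(2,2,2-trifluoroethoxy)phosphoryl]propanoate, KN(SiMe3)2, 18‑crown‑6, THF, −78 °C
Reagents that add atoms: methyl 2-[bis(2,2,2-trifluoroethoxy)phosphoryl]propanoate, COC(=O)C(C)P(=O)(OCC(F)(F)F)OCC(F)(F)F
Why: Still–Gennari olefination: the electron‑poor phosphonate eliminates fast from the kinetic adduct and should give the (Z)-2-methyl enoate, which places the ester (future C19) cis to C6, the aldehyde reacting far faster than the hindered enone.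

Step 10
Reactants: 15 methyl (2Z,5Z,7S,8E)-7-[(3E)-5-(TBDPS‑oxy)-3-methylpent-3-en-1-yl]-2,6,8-trimethyl-10-oxoundeca-2,5,8-trienoate
Product: 16 methyl (2Z,5Z,7S,8E)-10-(TBS‑oxy)-7-[(3E)-5-(TBDPS‑oxy)-3-methylpent-3-en-1-yl]-2,6,8-trimethylundeca-2,5,8,10-tetraenoate
Conditions: TBSOTf, Et3N, CH2Cl2, −78 → 0 °C
Reagents that add atoms: tert‑butyldimethylsilyl trifluoromethanesulfonate, CC(C)(C)[Si](C)(C)OS(=O)(=O)C(F)(F)F
Why: Soft enolisation of the methyl ketone removes a proton of the CH3 group and should give the cross‑conjugated 2‑silyloxydiene without changing the C10=C1 geometry or touching the enoate.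

Step 11
Reactants: 16 methyl (2Z,5Z,7S,8E)-10-(TBS‑oxy)-7-[(3E)-5-(TBDPS‑oxy)-3-methylpent-3-en-1-yl]-2,6,8-trimethylundeca-2,5,8,10-tetraenoate
Product: 17 methyl 2-(TBS‑oxy)-15-(TBDPS‑oxy)labda-1,7,13E-trien-19-oate (5α‑H, 9α‑H, 10β‑CH3, 4β‑CO2Me)
Conditions: PhMe (0.01 M), BHT (cat.), 160 °C, sealed tube
Reagents that add atoms: none
Why: Thermal type 1 intramolecular Diels–Alder reaction: a concerted suprafacial [4π+2π] addition of the (E)-2-silyloxydiene C3=C2–C1=C10 to the (Z)-enoate C4=C5, the closest known reaction type being the cyclisation of 1,7,9-decatrienoates (also with a methyl group on the tethered diene carbon) to angularly methylated octalins. Ring A closes as the new cyclohexene (bonds C5–C10 and C3–C4) and ring B closes in the fused mode through the four‑carbon tether C6–C7=C8–C9 when the C5–C10 bond forms, the tether overriding the electronic preference of the 2‑silyloxydiene for the other orientation. C4 relative to C5 is fixed by the Z enoate (ester cis to C6, hence C19 β and H‑5 α), and C5 relative to C10 by the E diene and the exo, tether‑anti transition state, in which the inside methyl on C10 ends cis to C6 and C19 and the ring fusion is trans. The face is controlled by C9: its hydrogen eclipses C10=C1 (least allylic strain) and the C11 chain stands anti to the incoming C5, so the chain ends equatorial (9β). The step needs exo over endo selectivity, and the substrate is expected to secure it through the cis C7=C8 bond of the tether, which spans the small C6–C5···C10–C9 torsion of the exo half‑chair but not the wide one of the endo mode, and through the absence of a Lewis acid that would favour the ester‑endo path.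

Step 12
Reactants: 17 methyl 2-(TBS‑oxy)-15-(TBDPS‑oxy)labda-1,7,13E-trien-19-oate
Product: 18 2-(TBS‑oxy)-15-(TBDPS‑oxy)labda-1,7,13E-trien-19-ol
Conditions: LiAlH4, THF, 0 → 25 °C
Reagents that add atoms: none
Why: Hydride reduction of the hindered axial ester to the neopentyl alcohol, the silyl enol ether and the silyl ether being inert to LiAlH4.

Step 13
Reactants: 18 2-(TBS‑oxy)-15-(TBDPS‑oxy)labda-1,7,13E-trien-19-ol
Product: 19 2-(TBS‑oxy)-15-(TBDPS‑oxy)labda-1,7,13E-trien-19-yl acetate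
Conditions: Ac2O, pyridine, DMAP (cat.), CH2Cl2, 25 °C
Reagents that add atoms: acetic anhydride, CC(=O)OC(C)=O
Why: DMAP‑catalysed acylation of the only free hydroxyl group installs the C19 acetate while O2 and O15 are still masked, which settles the differentiation of the three oxygens.

Step 14
Reactants: 19 2-(TBS‑oxy)-15-(TBDPS‑oxy)labda-1,7,13E-trien-19-yl acetate
Product: 21 15-hydroxy-2-oxolabda-7,13E-dien-19-yl acetate, via keto acetate silyl ether 20 (not isolated)
Conditions: HF·pyridine, pyridine, THF, 0 → 25 °C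
Reagents that add atoms: none
Why: Fluoride cleaves only Si–O bonds, so the enol ether should give the C2 ketone and the silyl ether the C15 alcohol, while the acetate is untouched.

Step 15
Reactants: 21 15-hydroxy-2-oxolabda-7,13E-dien-19-yl acetate
Product: 22 2α,15-dihydroxylabda-7,13E-dien-19-yl acetate (target)
Conditions: SmI2 (2.5 equiv), THF–H2O, 0 °C
Reagents that add atoms: none
Why: Single‑electron reduction of the ketone (ketyl, then carbanion protonated by water) should give, as dissolving‑metal reductions of hindered cyclohexanones do, the equatorial 2α‑alcohol because the oxygen of the intermediate avoids the two syn‑axial groups on C4 and C10 on the β face, while acetate, alkenes and the allylic alcohol are inert to SmI2–H2O.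

**Compound list**

1 | geraniol, (2E)-3,7-dimethylocta-2,6-dien-1-ol | CC(C)=CCC/C(C)=C/CO | starting material
2 | geranyl TBDPS ether, tert‑butyl{[(2E)-3,7-dimethylocta-2,6-dien-1-yl]oxy}diphenylsilane | CC(C)=CCC/C(C)=C/CO[Si](c1ccccc1)(c1ccccc1)C(C)(C)C | intermediate
3 | (2E,6E)-8-[(tert‑butyldiphenylsilyl)oxy]-2,6-dimethylocta-2,6-dien-1-ol | OC/C(C)=C/CC/C(C)=C/CO[Si](c1ccccc1)(c1ccccc1)C(C)(C)C | intermediate
4 | [(2S,3S)-3-[(3E)-5-[(tert‑butyldiphenylsilyl)oxy]-3-methylpent-3-en-1-yl]-2-methyloxiran-2-yl]methanol | OC[C@]1(C)O[C@H]1CC/C(C)=C/CO[Si](c1ccccc1)(c1ccccc1)C(C)(C)C | intermediate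
5 | 3-[(tert‑butyldimethylsilyl)oxy]propanal | O=CCCO[Si](C)(C)C(C)(C)C | starting material
6 | tert‑butyl{[(3Z)-4-iodopent-3-en-1-yl]oxy}dimethylsilane | I/C(C)=C\CCO[Si](C)(C)C(C)(C)C | intermediate
7 | [(2E)-5-[(tert‑butyldimethylsilyl)oxy]pent-2-en-2-yl]lithium (Li cis to the chain) | [Li]/C(C)=C\CCO[Si](C)(C)C(C)(C)C | intermediate (not isolated)
8 | bromo[(2Z)-5-[(tert‑butyldimethylsilyl)oxy]pent-2-en-2-yl]magnesium | Br[Mg]/C(C)=C\CCO[Si](C)(C)C(C)(C)C | intermediate (not isolated)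
9 | (2R,3S,6E)-8-[(tert‑butyldiphenylsilyl)oxy]-3-[(2Z)-5-[(tert‑butyldimethylsilyl)oxy]pent-2-en-2-yl]-2,6-dimethyloct-6-ene-1,2-diol | OC[C@](C)(O)[C@@H](CC/C(C)=C/CO[Si](c1ccccc1)(c1ccccc1)C(C)(C)C)/C(C)=C\CCO[Si](C)(C)C(C)(C)C | intermediate
10 | (2R,3S,6E)-8-[(tert‑butyldiphenylsilyl)oxy]-3-[(2Z)-5-[(tert‑butyldimethylsilyl)oxy]pent-2-en-2-yl]-2-hydroxy-2,6-dimethyloct-6-enal | O=C[C@](C)(O)[C@@H](CC/C(C)=C/CO[Si](c1ccccc1)(c1ccccc1)C(C)(C)C)/C(C)=C\CCO[Si](C)(C)C(C)(C)C | intermediate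
11 | (4R,5S,8E)-10-[(tert‑butyldiphenylsilyl)oxy]-5-[(2Z)-5-[(tert‑butyldimethylsilyl)oxy]pent-2-en-2-yl]-2-methoxy-4,8-dimethyldeca-2,8-dien-4-ol (2E/2Z mixture, enol ether geometry left open) | COC(C)=C[C@](C)(O)[C@@H](CC/C(C)=C/CO[Si](c1ccccc1)(c1ccccc1)C(C)(C)C)/C(C)=C\CCO[Si](C)(C)C(C)(C)C | intermediate (not isolated)
12 | (3E,5S,6Z)-9-[(tert‑butyldimethylsilyl)oxy]-5-[(3E)-5-[(tert‑butyldiphenylsilyl)oxy]-3-methylpent-3-en-1-yl]-4,6-dimethylnona-3,6-dien-2-one | CC(=O)/C=C(C)/[C@@H](CC/C(C)=C/CO[Si](c1ccccc1)(c1ccccc1)C(C)(C)C)/C(C)=C\CCO[Si](C)(C)C(C)(C)C | intermediate (not isolated)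
13 | (3E,5S,6Z)-5-[(3E)-5-[(tert‑butyldiphenylsilyl)oxy]-3-methylpent-3-en-1-yl]-9-hydroxy-4,6-dimethylnona-3,6-dien-2-one | CC(=O)/C=C(C)/[C@@H](CC/C(C)=C/CO[Si](c1ccccc1)(c1ccccc1)C(C)(C)C)/C(C)=C\CCO | intermediate
14 | (3Z,5S,6E)-5-[(3E)-5-[(tert‑butyldiphenylsilyl)oxy]-3-methylpent-3-en-1-yl]-4,6-dimethyl-8-oxonona-3,6-dienal | CC(=O)/C=C(C)/[C@@H](CC/C(C)=C/CO[Si](c1ccccc1)(c1ccccc1)C(C)(C)C)/C(C)=C\CC=O | intermediate
15 | methyl (2Z,5Z,7S,8E)-7-[(3E)-5-[(tert‑butyldiphenylsilyl)oxy]-3-methylpent-3-en-1-yl]-2,6,8-trimethyl-10-oxoundeca-2,5,8-trienoate | CC(=O)/C=C(C)/[C@@H](CC/C(C)=C/CO[Si](c1ccccc1)(c1ccccc1)C(C)(C)C)/C(C)=C\C/C=C(C)\C(=O)OC | intermediate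
16 | methyl (2Z,5Z,7S,8E)-10-[(tert‑butyldimethylsilyl)oxy]-7-[(3E)-5-[(tert‑butyldiphenylsilyl)oxy]-3-methylpent-3-en-1-yl]-2,6,8-trimethylundeca-2,5,8,10-tetraenoate | C=C(O[Si](C)(C)C(C)(C)C)/C=C(C)/[C@@H](CC/C(C)=C/CO[Si](c1ccccc1)(c1ccccc1)C(C)(C)C)/C(C)=C\C/C=C(C)\C(=O)OC | intermediate
17 | methyl 2-[(tert‑butyldimethylsilyl)oxy]-15-[(tert‑butyldiphenylsilyl)oxy]labda-1,7,13E-trien-19-oate (trans‑fused; 5α‑H, 9α‑H, 10β‑CH3, ester on the 4β axial carbon) | COC(=O)[C@@]1(C)CC(O[Si](C)(C)C(C)(C)C)=C[C@]2(C)[C@@H](CC/C(C)=C/CO[Si](c3ccccc3)(c3ccccc3)C(C)(C)C)C(C)=CC[C@@H]12 | intermediate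
18 | 2-[(tert‑butyldimethylsilyl)oxy]-15-[(tert‑butyldiphenylsilyl)oxy]labda-1,7,13E-trien-19-ol | OC[C@@]1(C)CC(O[Si](C)(C)C(C)(C)C)=C[C@]2(C)[C@@H](CC/C(C)=C/CO[Si](c3ccccc3)(c3ccccc3)C(C)(C)C)C(C)=CC[C@@H]12 | intermediate
19 | 2-[(tert‑butyldimethylsilyl)oxy]-15-[(tert‑butyldiphenylsilyl)oxy]labda-1,7,13E-trien-19-yl acetate | CC(=O)OC[C@@]1(C)CC(O[Si](C)(C)C(C)(C)C)=C[C@]2(C)[C@@H](CC/C(C)=C/CO[Si](c3ccccc3)(c3ccccc3)C(C)(C)C)C(C)=CC[C@@H]12 | intermediate
20 | 15-[(tert‑butyldiphenylsilyl)oxy]-2-oxolabda-7,13E-dien-19-yl acetate | CC(=O)OC[C@@]1(C)CC(=O)C[C@]2(C)[C@@H](CC/C(C)=C/CO[Si](c3ccccc3)(c3ccccc3)C(C)(C)C)C(C)=CC[C@@H]12 | intermediate (not isolated)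
21 | 15-hydroxy-2-oxolabda-7,13E-dien-19-yl acetate | CC(=O)OC[C@@]1(C)CC(=O)C[C@]2(C)[C@@H](CC/C(C)=C/CO)C(C)=CC[C@@H]12 | intermediate
22 | 2α,15-dihydroxylabda-7,13E-dien-19-yl acetate, [(1S,3R,4aR,5S,8aR)-3-hydroxy-5-[(3E)-5-hydroxy-3-methylpent-3-en-1-yl]-1,4a,6-trimethyl-1,2,3,4,4a,5,8,8a-octahydronaphthalen-1-yl]methyl acetate | CC(=O)OC[C@@]1(C)C[C@H](O)C[C@]2(C)[C@@H](CC/C(C)=C/CO)C(C)=CC[C@@H]12 | target

**Count and risks**

Total: 15 steps. Longest linear sequence: 14 steps (steps 1–3 and 5–15 from geraniol; step 4 is a one‑step branch).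

Risk 1, step 11. The cycloaddition may run through the ester‑endo mode and give the cis ring fusion. It may add to the other face of the diene relative to C9. At 160 °C it may also be outrun by a 1,5‑hydrogen shift of the cis‑methyl silyloxydiene or by Z to E isomerisation of the enoate. The fallback sets out from aldehyde 14 and returns at 17. Knoevenagel condensation of 14 with dimethyl malonate (TiCl4, pyridine, THF, 0 °C) should give the dimethyl alkylidenemalonate F1, and soft enolisation (TBSOTf, Et3N) its 2‑silyloxydiene F2. This doubly activated dienophile has no E/Z isomers and always has one ester endo, so it should cyclise at 25–80 °C to the geminal diester F3, in which C4 is not yet a stereocentre. The less hindered equatorial 4α ester is then reduced with LiAlH(OtBu)3 to the 18‑alcohol F4. F4 is deoxygenated by the Barton–McCombie method through its imidazolyl thiocarbonate F5 (Bu3SnH, AIBN, PhMe, 110 °C), which gives 17.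

Risk 2, step 5. The hindered alkenyl nucleophile may fail to attack the secondary epoxide carbon that sits next to the fully substituted one. The alkoxide of 4 may also undergo Payne rearrangement, so that attack shifts to C1. The fallback sets out from epoxy alcohol 4 and returns at 9. The slim alkynylalane Et2AlC≡CCH2CH2OTBS (from tert‑butyl(but-3-yn-1-yloxy)dimethylsilane, n‑BuLi and Et2AlCl; PhMe, 0 °C) is delivered from the aluminium alkoxide to C9 with inversion and should give the alkynyl diol F6. Silylation of the primary hydroxyl with ClSiMe2H and Et3N, followed by intramolecular syn hydrosilylation (H2PtCl6 cat.), places silicon on C8 and hydrogen on C7 in the cyclic siloxane F7, which fixes the 7Z geometry. Iododesilylation with retention (N‑iodosuccinimide, MeCN) gives the alkenyl iodide diol F8, and Negishi methylation (Me2Zn, Pd(PPh3)4, THF) gives 9.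

Risk 3, step 15. The ketyl or carbanion may be protonated from the open α face, which gives the axial 2β‑alcohol, or the reduction may stall. The fallback sets out from acetate 19 and returns at 22. Aqueous oxalic acid in THF hydrolyses only the silyl enol ether and gives ketone 20, now isolated. NaBH4 (MeOH, 0 °C) attacks from the open α face and should give the 2β‑alcohol F9. Its triflate F10 (Tf2O, pyridine, CH2Cl2, −20 °C) is displaced with inversion by nitrite (KNO2, 18‑crown‑6, DMF; Lattrell–Dax inversion) to give the 2α‑alcohol F11. HF·pyridine then removes the TBDPS group and gives 22.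

**Further compounds**

F1 | step 11 | dimethyl 2-[(3Z,5S,6E)-5-[(3E)-5-[(tert‑butyldiphenylsilyl)oxy]-3-methylpent-3-en-1-yl]-4,6-dimethyl-8-oxonona-3,6-dien-1-ylidene]propanedioate | CC(=O)/C=C(C)/[C@@H](CC/C(C)=C/CO[Si](c1ccccc1)(c1ccccc1)C(C)(C)C)/C(C)=C\CC=C(C(=O)OC)C(=O)OC
F2 | step 11 | dimethyl 2-[(3Z,5S,6E)-8-[(tert‑butyldimethylsilyl)oxy]-5-[(3E)-5-[(tert‑butyldiphenylsilyl)oxy]-3-methylpent-3-en-1-yl]-4,6-dimethylnona-3,6,8-trien-1-ylidene]propanedioate | C=C(O[Si](C)(C)C(C)(C)C)/C=C(C)/[C@@H](CC/C(C)=C/CO[Si](c1ccccc1)(c1ccccc1)C(C)(C)C)/C(C)=C\CC=C(C(=O)OC)C(=O)OC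
F3 | step 11 | dimethyl 2-[(tert‑butyldimethylsilyl)oxy]-15-[(tert‑butyldiphenylsilyl)oxy]labda-1,7,13E-triene-18,19-dioate | COC(=O)C1(C(=O)OC)CC(O[Si](C)(C)C(C)(C)C)=C[C@]2(C)[C@@H](CC/C(C)=C/CO[Si](c3ccccc3)(c3ccccc3)C(C)(C)C)C(C)=CC[C@@H]12
F4 | step 11 | methyl 2-[(tert‑butyldimethylsilyl)oxy]-15-[(tert‑butyldiphenylsilyl)oxy]-18-hydroxylabda-1,7,13E-trien-19-oate | COC(=O)[C@@]1(CO)CC(O[Si](C)(C)C(C)(C)C)=C[C@]2(C)[C@@H](CC/C(C)=C/CO[Si](c3ccccc3)(c3ccccc3)C(C)(C)C)C(C)=CC[C@@H]12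
F5 | step 11 | methyl 2-[(tert‑butyldimethylsilyl)oxy]-15-[(tert‑butyldiphenylsilyl)oxy]-18-[(1H-imidazol-1-ylcarbonothioyl)oxy]labda-1,7,13E-trien-19-oate | COC(=O)[C@@]1(COC(=S)n2ccnc2)CC(O[Si](C)(C)C(C)(C)C)=C[C@]2(C)[C@@H](CC/C(C)=C/CO[Si](c3ccccc3)(c3ccccc3)C(C)(C)C)C(C)=CC[C@@H]12
F6 | step 5 | (2R,3S,6E)-8-[(tert‑butyldiphenylsilyl)oxy]-3-[4-[(tert‑butyldimethylsilyl)oxy]but-1-yn-1-yl]-2,6-dimethyloct-6-ene-1,2-diol | OC[C@](C)(O)[C@@H](CC/C(C)=C/CO[Si](c1ccccc1)(c1ccccc1)C(C)(C)C)C#CCCO[Si](C)(C)C(C)(C)C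
F7 | step 5 | (3E,4R,5R)-3-{3-[(tert‑butyldimethylsilyl)oxy]propylidene}-4-[(3E)-5-[(tert‑butyldiphenylsilyl)oxy]-3-methylpent-3-en-1-yl]-2,2,5-trimethyl-1,2-oxasilinan-5-ol | C[Si]1(C)OC[C@](C)(O)[C@@H](CC/C(C)=C/CO[Si](c2ccccc2)(c2ccccc2)C(C)(C)C)/C1=C\CCO[Si](C)(C)C(C)(C)C
F8 | step 5 | (2R,3R,6E)-8-[(tert‑butyldiphenylsilyl)oxy]-3-[(1E)-4-[(tert‑butyldimethylsilyl)oxy]-1-iodobut-1-en-1-yl]-2,6-dimethyloct-6-ene-1,2-diol | OC[C@](C)(O)[C@@H](CC/C(C)=C/CO[Si](c1ccccc1)(c1ccccc1)C(C)(C)C)/C(I)=C\CCO[Si](C)(C)C(C)(C)C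
F9 | step 15 | 15-[(tert‑butyldiphenylsilyl)oxy]-2β-hydroxylabda-7,13E-dien-19-yl acetate | CC(=O)OC[C@@]1(C)C[C@@H](O)C[C@]2(C)[C@@H](CC/C(C)=C/CO[Si](c3ccccc3)(c3ccccc3)C(C)(C)C)C(C)=CC[C@@H]12
F10 | step 15 | 15-[(tert‑butyldiphenylsilyl)oxy]-2β-[(trifluoromethanesulfonyl)oxy]labda-7,13E-dien-19-yl acetate | CC(=O)OC[C@@]1(C)C[C@@H](OS(=O)(=O)C(F)(F)F)C[C@]2(C)[C@@H](CC/C(C)=C/CO[Si](c3ccccc3)(c3ccccc3)C(C)(C)C)C(C)=CC[C@@H]12
F11 | step 15 | 15-[(tert‑butyldiphenylsilyl)oxy]-2α-hydroxylabda-7,13E-dien-19-yl acetate | CC(=O)OC[C@@]1(C)C[C@H](O)C[C@]2(C)[C@@H](CC/C(C)=C/CO[Si](c3ccccc3)(c3ccccc3)C(C)(C)C)C(C)=CC[C@@H]12
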